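**Plan**

- Retrosynthesis: the C4–O bond is cut first (oxygen handed from O5 to an enone), then the C2 carbonyl oxygen (ene oxidation of a C2=C3 alkene), then C5–O (anti opening of a C5–C6 oxirane). The oxirane C5–O and C6–O bonds, the C7 benzoate and the C1–O bond go last, back to Birch-reduced benzoic acid.
- Enabling feature (C1 = carbinol carbon bearing C7H2OBz, C2 = ketone, then C3, C4, C5, C6): O1 and O6 are cis and O5 is trans to them. This is the imprint of a C5–C6 oxirane syn to O1 on one of the two mirror-related alkenes (C5=C6, C2=C3) of a 1-substituted cyclohexa-2,5-dien-1-ol whose mirror plane passes through C1 and C4.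
- Forward: the carbocycle is the benzene ring of benzoic acid, dearomatized and never opened. The oxirane is the only ring built for the target's stereochemistry; the dioxolane and dioxaborolane rings are temporary.
- Stereochemistry: the catalyst-controlled epoxidation sets C1, C5 and C6 at once, water then inverts C5, and O5 hands the last oxygen to the same face of C4.

Key step: step 6

Numbering: the ring locants C1–C6 and C7 defined above are used for every intermediate; the target's own name uses standard locants.
Assumption: the sense of induction of the bishydroxamic acid ligand on this substrate class is not known, so the ligand antipode that gives the epoxide drawn for step 6 is chosen by a trial run.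

**Route**

Step 1
Reactants: 1 benzoic acid
Product: 3 cyclohexa-2,5-diene-1-carboxylic acid, via sodium cyclohexa-2,5-diene-1-carboxylate 2 (not isolated)
Conditions: Na, EtOH, NH3(l), −78 to −33 °C; NH4Cl; then aq. HCl
Reagents that add atoms: none
Why: Birch reduction of a benzoate places the two new hydrogens at the ipso and para carbons, so the skipped 2,5-diene should form and survive the cold acidic work-up.

Step 2
Reactants: 3 cyclohexa-2,5-diene-1-carboxylic acid
Product: 4 methyl cyclohexa-2,5-diene-1-carboxylate
Conditions: MeI, KHCO3, DMF, rt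
Reagents that add atoms: iodomethane CI
Why: O-alkylation of the carboxylate (SN2 esterification) under bicarbonate, a base too weak to move the skipped diene into conjugation.

Step 3
Reactants: 4 methyl cyclohexa-2,5-diene-1-carboxylate
Product: 6 methyl 1-hydroxycyclohexa-2,5-diene-1-carboxylate, via potassium dienolate 5 (not isolated)
Conditions: KN(SiMe3)2, THF, −78 °C; 3-phenyl-2-(phenylsulfonyl)oxaziridine, −78 °C; aq. NH4Cl
Reagents that add atoms: 3-phenyl-2-(phenylsulfonyl)oxaziridine O=S(=O)(c1ccccc1)N1OC1c1ccccc1
Why: Enolate hydroxylation with an N-sulfonyloxaziridine should occur at C1, the position at which these cross-conjugated dienolates are alkylated in Birch reductive alkylations, and C1 stays on the mirror plane so no stereocentre arises yet.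

Step 4
Reactants: 6 methyl 1-hydroxycyclohexa-2,5-diene-1-carboxylate
Product: 7 1-(hydroxymethyl)cyclohexa-2,5-dien-1-ol
Conditions: LiAlH4, THF, 0 °C; then H2O
Reagents that add atoms: none
Why: Hydride reduction of the ester to the primary alcohol under basic conditions, which leave the acid-sensitive dienol and the isolated alkenes alone.

Step 5
Reactants: 7 1-(hydroxymethyl)cyclohexa-2,5-dien-1-ol, 8 benzoyl chloride
Product: 9 (1-hydroxycyclohexa-2,5-dien-1-yl)methyl benzoate
Conditions: BzCl (1.05 equiv), pyridine, CH2Cl2, −20 to 0 °C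
Reagents that add atoms: benzoyl chloride O=C(Cl)c1ccccc1
Why: Selective acylation of the primary hydroxyl over the hindered tertiary one installs the C7 benzoate of the target and leaves O1–H as the only hydroxyl able to bind a metal.

Step 6
Reactants: 9 (1-hydroxycyclohexa-2,5-dien-1-yl)methyl benzoate
Product: 10 [(1S,2S,6S)-2-hydroxy-7-oxabicyclo[4.1.0]hept-3-en-2-yl]methyl benzoate
Conditions: Hf(OtBu)4 (10 mol %), one antipode of N,N'-(trans-cyclohexane-1,2-diyl)bis(N-hydroxy-2,2-diphenylacetamide) (12 mol %), cumene hydroperoxide (1.3 equiv), MgO, 4 Å MS, toluene, 0 °C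
Reagents that add atoms: cumene hydroperoxide CC(C)(OO)c1ccccc1
Why: Proposed new method: the tertiary alkoxide of 9 and the hydroperoxide should both bind the tetravalent hafnium centre held by the twofold-symmetric bishydroxamate, which then passes the activated peroxide oxygen to the alkene on the face of C1–O; the closest known reactions are the Hf(OtBu)4- or Zr(OtBu)4-bishydroxamic acid epoxidations of tertiary allylic and homoallylic alcohols and the Ti(OiPr)4/tartrate (Sharpless) desymmetrization of divinyl carbinols, none of which has been shown on a cyclohexa-2,5-dien-1-ol. The oxirane (O, C5, C6) closes by one concerted oxygen-atom transfer to both alkene carbons, a [2+1] addition without an open intermediate, so the cis geometry is kept. C5 and C6 are set by the syn delivery from the metal bound at O1, and C1, until then a prochiral centre on the mirror plane through C1 and C4, becomes stereogenic according to which enantiotopic alkene (C5=C6 or C2=C3) the chiral ligand selects. The step therefore needs enantiotopic-group selectivity, which only the ligand can supply, and syn facial selectivity, which O1 coordination secures because the C7 oxygen is masked as a benzoate and cannot compete as a directing hydroxyl. Any mirror-image epoxide that forms still carries the alkene the catalyst prefers and should be consumed faster by a second epoxidation to the meso bis-epoxide, which should raise the enantiomeric purity of 10 as conversion proceeds.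

Step 7
Reactants: 10 [(1S,2S,6S)-2-hydroxy-7-oxabicyclo[4.1.0]hept-3-en-2-yl]methyl benzoate
Product: 11 [(1S,5R,6S)-1,5,6-trihydroxycyclohex-2-en-1-yl]methyl benzoate
Conditions: HClO4 (cat.), THF/H2O (3:1), 0 °C to rt
Reagents that add atoms: water O
Why: Acid-catalysed anti (SN2-type) epoxide hydrolysis should take place at C5, remote from the fully substituted and inductively deactivated C1, so C5 is inverted (O5 trans to O6) while C6 keeps the oxirane oxygen cis to O1.

Step 8
Reactants: 11 [(1S,5R,6S)-1,5,6-trihydroxycyclohex-2-en-1-yl]methyl benzoate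
Product: 13 [(1S,5R,6S)-1,6-(isopropylidenedioxy)-5-[(2-methoxypropan-2-yl)oxy]cyclohex-2-en-1-yl]methyl benzoate, via acetonide alcohol 12 (not isolated)
Conditions: Me2C(OMe)2, PPTS (cat.), CH2Cl2, rt; then 2-methoxypropene (excess), 0 °C; Et3N
Reagents that add atoms: 2,2-dimethoxypropane COC(C)(C)OC; 2-methoxypropene COC(C)=C
Why: Thermodynamic acetalization closes the cis-fused dioxolane on the cis O1/O6 pair and not on the trans O5/O6 pair, and the remaining O5–H is then capped as an acid-labile mixed acetal so that it is not acetylated in step 9.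

Step 9
Reactants: 13 [(1S,5R,6S)-1,6-(isopropylidenedioxy)-5-[(2-methoxypropan-2-yl)oxy]cyclohex-2-en-1-yl]methyl benzoate
Product: 16 [(1S,5R,6S)-1,6-(isopropylidenedioxy)-5-[(2-methoxypropan-2-yl)oxy]-2-oxocyclohex-3-en-1-yl]methyl benzoate, via allylic hydroperoxide 14 (not isolated), via allylic peracetate 15 (not isolated)
Conditions: O2, 5,10,15,20-tetraphenylporphyrin (cat.), hν (visible), CH2Cl2, 0 °C; then Ac2O, pyridine, DMAP (cat.), 0 °C to rt
Reagents that add atoms: dioxygen (as singlet oxygen) O=O
Why: In the Schenck ene reaction only C4 offers an allylic hydrogen (C1 is quaternary), so oxygen must bond to C2 with the alkene moving to C3=C4, and Kornblum–DeLaMare-type elimination of the derived peracetate then gives the enone, erasing the uncontrolled C2 centre.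

Step 10
Reactants: 16 [(1S,5R,6S)-1,6-(isopropylidenedioxy)-5-[(2-methoxypropan-2-yl)oxy]-2-oxocyclohex-3-en-1-yl]methyl benzoate
Product: 17 [(1S,5R,6S)-5-hydroxy-1,6-(isopropylidenedioxy)-2-oxocyclohex-3-en-1-yl]methyl benzoate
Conditions: PPTS (cat.), MeOH, 0 °C; Et3N
Reagents that add atoms: none
Why: Acid-catalysed transacetalization to methanol cleaves the acyclic mixed acetal far faster than the cyclic isopropylidene acetal, freeing O5–H as the tether for step 11.

Step 11
Reactants: 17 [(1S,5R,6S)-5-hydroxy-1,6-(isopropylidenedioxy)-2-oxocyclohex-3-en-1-yl]methyl benzoate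
Product: 19 [(1S,4R,5R,6S)-4,5-dihydroxy-1,6-(isopropylidenedioxy)-2-oxocyclohexyl]methyl benzoate, via cyclic phenylboronate 18 (not isolated)
Conditions: PhB(OH)2 (1.5 equiv), iPr2NH (20 mol %), 4 Å MS, CH2Cl2, rt; then H2O2, aq. NaHCO3, THF, 0 °C
Reagents that add atoms: phenylboronic acid OB(O)c1ccccc1
Why: Boronic acid hemiester-tethered intramolecular oxa-Michael addition, known for γ-hydroxy enones including 4-hydroxycyclohexenones, delivers the boron-bound hydroxyl from O5 to C4 through a cis-fused five-membered dioxaborolane (5-exo-trig), which fixes C4 with O4 cis to O5 before oxidative cleavage of the boron unit.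

Step 12
Reactants: 19 [(1S,4R,5R,6S)-4,5-dihydroxy-1,6-(isopropylidenedioxy)-2-oxocyclohexyl]methyl benzoate, 8 benzoyl chloride
Product: 20 [(1S,4R,5R,6S)-5-(benzoyloxy)-4-hydroxy-1,6-(isopropylidenedioxy)-2-oxocyclohexyl]methyl benzoate
Conditions: BzCl (1.1 equiv), Ph2BOCH2CH2NH2 (10 mol %), iPr2NEt, MeCN, rt
Reagents that add atoms: benzoyl chloride O=C(Cl)c1ccccc1
Why: Borinic acid-catalysed regioselective monoacylation of a cis-1,2-diol goes to the equatorial oxygen, as with pyranoside cis-diols, and in the favoured chair (C7H2OBz equatorial) that oxygen is O5 while O4 is axial.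

Step 13
Reactants: 20 [(1S,4R,5R,6S)-5-(benzoyloxy)-4-hydroxy-1,6-(isopropylidenedioxy)-2-oxocyclohexyl]methyl benzoate
Product: 21 [(1S,2S,3R,4R)-3-(benzoyloxy)-1,2,4-trihydroxy-6-oxocyclohexyl]methyl benzoate (CNP0127041.1)
Conditions: TFA/H2O (9:1), CH2Cl2, 0 °C to rt
Reagents that add atoms: none
Why: Acid hydrolysis of the isopropylidene acetal frees O1–H and O6–H under cold, short conditions chosen to avoid benzoyl migration and dehydration of the β-hydroxy ketone.

**Compound list**

1 | benzoic acid | OC(=O)c1ccccc1 | starting material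
2 | sodium cyclohexa-2,5-diene-1-carboxylate | [Na+].[O-]C(=O)C1C=CCC=C1 | intermediate (not isolated)
3 | cyclohexa-2,5-diene-1-carboxylic acid | OC(=O)C1C=CCC=C1 | intermediate
4 | methyl cyclohexa-2,5-diene-1-carboxylate | COC(=O)C1C=CCC=C1 | intermediate
5 | potassium dienolate of 4, potassium (cyclohexa-2,5-dien-1-ylidene)(methoxy)methanolate | [K+].[O-]C(OC)=C1C=CCC=C1 | intermediate (not isolated)
6 | methyl 1-hydroxycyclohexa-2,5-diene-1-carboxylate | COC(=O)C1(O)C=CCC=C1 | intermediate
7 | 1-(hydroxymethyl)cyclohexa-2,5-dien-1-ol | OCC1(O)C=CCC=C1 | intermediate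
8 | benzoyl chloride | O=C(Cl)c1ccccc1 | starting material
9 | (1-hydroxycyclohexa-2,5-dien-1-yl)methyl benzoate | O=C(OCC1(O)C=CCC=C1)c1ccccc1 | intermediate
10 | [(1S,2S,6S)-2-hydroxy-7-oxabicyclo[4.1.0]hept-3-en-2-yl]methyl benzoate (oxirane syn to the tertiary OH) | O=C(OC[C@@]1(O)C=CC[C@@H]2O[C@H]12)c1ccccc1 | intermediate
11 | [(1S,5R,6S)-1,5,6-trihydroxycyclohex-2-en-1-yl]methyl benzoate | O=C(OC[C@@]1(O)C=CC[C@@H](O)[C@@H]1O)c1ccccc1 | intermediate
12 | [(1S,5R,6S)-5-hydroxy-1,6-(isopropylidenedioxy)cyclohex-2-en-1-yl]methyl benzoate | O=C(OC[C@]12OC(C)(C)O[C@H]1[C@H](O)CC=C2)c1ccccc1 | intermediate (not isolated)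
13 | [(1S,5R,6S)-1,6-(isopropylidenedioxy)-5-[(2-methoxypropan-2-yl)oxy]cyclohex-2-en-1-yl]methyl benzoate | O=C(OC[C@]12OC(C)(C)O[C@H]1[C@H](OC(C)(C)OC)CC=C2)c1ccccc1 | intermediate
14 | [(1S,2RS,5R,6S)-2-hydroperoxy-1,6-(isopropylidenedioxy)-5-[(2-methoxypropan-2-yl)oxy]cyclohex-3-en-1-yl]methyl benzoate | O=C(OC[C@]12OC(C)(C)O[C@H]1[C@H](OC(C)(C)OC)C=CC2OO)c1ccccc1 | intermediate (not isolated)
15 | [(1S,2RS,5R,6S)-2-(acetylperoxy)-1,6-(isopropylidenedioxy)-5-[(2-methoxypropan-2-yl)oxy]cyclohex-3-en-1-yl]methyl benzoate | O=C(OC[C@]12OC(C)(C)O[C@H]1[C@H](OC(C)(C)OC)C=CC2OOC(C)=O)c1ccccc1 | intermediate (not isolated)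
16 | [(1S,5R,6S)-1,6-(isopropylidenedioxy)-5-[(2-methoxypropan-2-yl)oxy]-2-oxocyclohex-3-en-1-yl]methyl benzoate | O=C(OC[C@]12OC(C)(C)O[C@H]1[C@H](OC(C)(C)OC)C=CC2=O)c1ccccc1 | intermediate
17 | [(1S,5R,6S)-5-hydroxy-1,6-(isopropylidenedioxy)-2-oxocyclohex-3-en-1-yl]methyl benzoate | O=C(OC[C@]12OC(C)(C)O[C@H]1[C@H](O)C=CC2=O)c1ccccc1 | intermediate
18 | [(1S,4R,5R,6S)-1,6-(isopropylidenedioxy)-2-oxo-4,5-[(phenylboranediyl)bis(oxy)]cyclohexyl]methyl benzoate (cis-fused dioxaborolane on O4/O5) | O=C(OC[C@]12OC(C)(C)O[C@H]1[C@@H]3OB(c4ccccc4)O[C@@H]3CC2=O)c1ccccc1 | intermediate (not isolated)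
19 | [(1S,4R,5R,6S)-4,5-dihydroxy-1,6-(isopropylidenedioxy)-2-oxocyclohexyl]methyl benzoate | O=C(OC[C@]12OC(C)(C)O[C@H]1[C@H](O)[C@H](O)CC2=O)c1ccccc1 | intermediate
20 | [(1S,4R,5R,6S)-5-(benzoyloxy)-4-hydroxy-1,6-(isopropylidenedioxy)-2-oxocyclohexyl]methyl benzoate | O=C(OC[C@]12OC(C)(C)O[C@H]1[C@H](OC(=O)c3ccccc3)[C@H](O)CC2=O)c1ccccc1 | intermediate
21 | [(1S,2S,3R,4R)-3-(benzoyloxy)-1,2,4-trihydroxy-6-oxocyclohexyl]methyl benzoate, CNP0127041.1 | O=C(OC[C@@]1(O)C(=O)C[C@@H](O)[C@@H](OC(=O)c2ccccc2)[C@@H]1O)c1ccccc1 | target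

**Step count and risks**

Total: 13 steps. Longest linear sequence: 13 steps (1 to 21); 8 enters twice as the acylating agent.

Steps most likely to fail:

1. Step 6 (proposed new method). The ligand may discriminate poorly between the two enantiotopic alkenes, or oxygen transfer to the hindered tertiary alkoxide may be slow enough for Lewis-acid opening of the product to compete.
Fallback, by known chemistry, setting out from 9: VO(acac)2 (cat.) with tert-butyl hydroperoxide in CH2Cl2 at 0 °C (hydroxyl-directed epoxidation, stopped before bis-epoxide builds up) should give the racemic syn-epoxy alcohol F1. Hydrolysis as in step 7 gives the racemic triol F2, and Me2C(OMe)2/PPTS gives the racemic acetonide alcohol F3. Lipase-catalysed acetylation (Candida antarctica lipase B, vinyl acetate, tert-butyl methyl ether, 30 °C) then resolves F3 at its only secondary hydroxyl. By the usual size model for lipases (large flank C6, medium flank C4H2) the (5R)-antipode should be the one acetylated, giving the acetate F4. F4 is separated from the unreacted antipode and hydrolysed with the same lipase in pH 7 phosphate buffer. This comes back to the route at 12, which is taken through the second half of step 8 (2-methoxypropene) to 13; if the enzyme prefers the other antipode, the unreacted alcohol is 12 itself.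

2. Step 9. The ene reaction of an electron-poor cis-disubstituted ring alkene may be too slow, so that sensitizer bleaching and loss of the acid-labile mixed acetal overtake hydroperoxide formation.
Fallback, setting out from 13: m-chloroperbenzoic acid buffered with NaHCO3 epoxidises C2=C3 to the epoxide F5 (either face serves). PhSeNa (from PhSeSePh and NaBH4, EtOH) should open it at C3, away from the quaternary C1, to the hydroxy selenide F6. Oxidation with H2O2 and syn-elimination of the selenoxide away from the carbinol carbon gives the allylic alcohol F7 with the C3=C4 alkene, and NaHCO3-buffered Dess–Martin oxidation returns to the route at 16.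

3. Step 12. Acylation may not distinguish O5–H from O4–H, the benzoyl group may migrate between these cis oxygens, or base may eliminate O4 from the β-hydroxy ketone.
Fallback, setting out from 19: 2-chloro-1,1,1-trimethoxyethane with camphorsulfonic acid (cat.) gives the cyclic orthoester F8 across O4 and O5. Brief aqueous acetic acid opens it, as cyclic orthoesters of cis-cyclohexanediols do, to the axial ester, here the O4 chloroacetate F9 with O5–H free. Benzoylation (8, pyridine, DMAP) gives the O4-chloroacetyl O5-benzoyl compound F10, and thiourea with NaHCO3 in MeOH removes the chloroacetate, returning to the route at 20.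

**Further compounds**

F1 | step 6 | racemic (2-hydroxy-7-oxabicyclo[4.1.0]hept-3-en-2-yl)methyl benzoate, oxirane syn to OH (10 plus its mirror image) | O=C(OC[C@@]1(O)C=CC[C@@H]2O[C@H]12)c1ccccc1.O=C(OC[C@]1(O)C=CC[C@H]2O[C@@H]12)c1ccccc1
F2 | step 6 | racemic (1,5,6-trihydroxycyclohex-2-en-1-yl)methyl benzoate, 1,6-cis-5,6-trans (11 plus its mirror image) | O=C(OC[C@@]1(O)C=CC[C@@H](O)[C@@H]1O)c1ccccc1.O=C(OC[C@]1(O)C=CC[C@H](O)[C@H]1O)c1ccccc1
F3 | step 6 | racemic [5-hydroxy-1,6-(isopropylidenedioxy)cyclohex-2-en-1-yl]methyl benzoate (12 plus its mirror image) | O=C(OC[C@]12OC(C)(C)O[C@H]1[C@H](O)CC=C2)c1ccccc1.O=C(OC[C@@]12OC(C)(C)O[C@@H]1[C@@H](O)CC=C2)c1ccccc1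
F4 | step 6 | [(1S,5R,6S)-5-acetoxy-1,6-(isopropylidenedioxy)cyclohex-2-en-1-yl]methyl benzoate | O=C(OC[C@]12OC(C)(C)O[C@H]1[C@H](OC(C)=O)CC=C2)c1ccccc1
F5 | step 9 | 2,3-epoxide of 13 (oxirane on C2–C3, face not fixed) | O=C(OC[C@]12OC(C)(C)O[C@H]1[C@H](OC(C)(C)OC)CC3OC32)c1ccccc1
F6 | step 9 | 2-hydroxy-3-(phenylselanyl) compound from F5 (trans opening at C3) | O=C(OC[C@]12OC(C)(C)O[C@H]1[C@H](OC(C)(C)OC)CC([Se]c3ccccc3)C2O)c1ccccc1
F7 | step 9 | 2-hydroxy-3-ene allylic alcohol (the C2 alcohol corresponding to enone 16) | O=C(OC[C@]12OC(C)(C)O[C@H]1[C@H](OC(C)(C)OC)C=CC2O)c1ccccc1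
F8 | step 12 | O4,O5-[2-chloro-1-methoxyethylidene] cyclic orthoester of 19 | O=C(OC[C@]12OC(C)(C)O[C@H]1[C@@H]3OC(CCl)(OC)O[C@@H]3CC2=O)c1ccccc1
F9 | step 12 | O4-chloroacetate of 19 (O5–H free) | O=C(OC[C@]12OC(C)(C)O[C@H]1[C@H](O)[C@H](OC(=O)CCl)CC2=O)c1ccccc1
F10 | step 12 | O4-chloroacetate of 20 (O5 benzoate, O4 chloroacetate) | O=C(OC[C@]12OC(C)(C)O[C@H]1[C@H](OC(=O)c3ccccc3)[C@H](OC(=O)CCl)CC2=O)c1ccccc1
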